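**Retrosynthetic overview**

1. Target 42 ⇒ ester 40 (last step: peracid epoxidation of C1=C10) ⇒ 8-hydroxy heliangolide 32 + (2R,3R)-epoxyangelic acid 38 (Sharpless epoxidation route from angelic acid).
2. 32 ⇒ seco-aldehyde 30 by the C7–C8 disconnection. The strategy rests on C7, the β carbon of the C12 γ-lactone, being bonded to the C8 carbinol while C11 carries the exocyclic methylene C13: a C8 ketyl can add to C7 of a 3-(acetoxymethyl)butenolide, and loss of the C13 acetate unveils C11=C13 as the ten-membered carbocycle (C1–C10) closes.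
3. 30 ⇒ iodobutenolide 14 + aldehyde 23 (C3–C4 bond by Nozaki–Hiyama–Kishi coupling; C3 then set by oxidation and CBS reduction).
4. 14 ⇐ (S)-but-3-ene-1,2-diol (C6 from the chiral pool, Z-iodoalkene by Stork–Zhao olefination, butenolide by ring-closing metathesis); 23 ⇐ but-3-yn-1-ol (carboalumination fixes E-C1=C10).
5. Ring order: butenolide (step 7), ten-membered carbocycle (step 17), C1–C10 oxirane (step 22); the side-chain oxirane is made separately (step 19).

Key step: step 17

Remark: germacranolide numbering (C1–C15) is used for all intermediates; (S)-but-3-ene-1,2-diol, 2-(bromomethyl)acrylic acid and angelic acid are taken as commercial; the CIP label at C6 changes (S in 1–14, R from 24 on) with no change in spatial arrangement.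

**Route**

Step 1
Reactants: 1 (S)-but-3-ene-1,2-diol; 2 chlorotriethylsilane
Product: 3 (S)-3,4-bis(triethylsilyloxy)but-1-ene
Conditions: Et3SiCl (2.3 equiv), imidazole, CH2Cl2, 0 °C to rt
Reagents that add atoms: chlorotriethylsilane, CC[Si](Cl)(CC)CC
Why: Silyl ether formation on both hydroxyls masks the future C6 carbinol (stereocenter from the chiral pool) and gives a primary triethylsilyl ether that step 2 can oxidize directly.

Step 2
Reactants: 3 (S)-3,4-bis(triethylsilyloxy)but-1-ene
Product: 4 (S)-2-(triethylsilyloxy)but-3-enal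
Conditions: (COCl)2, DMSO, CH2Cl2, −78 to −40 °C; iPr2NEt, −78 °C; used crude
Reagents that add atoms: none
Why: Swern oxidation converts a primary triethylsilyl ether directly into the aldehyde while the secondary silyl ether stays, and the hindered base and low temperature are chosen because the α-silyloxy β,γ-unsaturated aldehyde enolizes easily.

Step 3
Reactants: 4 (S)-2-(triethylsilyloxy)but-3-enal; 5 ethyltriphenylphosphonium iodide; 6 iodine
Product: 7 (3S,4Z)-5-iodo-3-(triethylsilyloxy)hexa-1,4-diene
Conditions: 5, n-BuLi, THF, 0 °C; I2, −78 °C; NaN(SiMe3)2, −78 to −20 °C; then 4, −78 °C to rt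
Reagents that add atoms: ethyltriphenylphosphonium iodide, CC[P+](c1ccccc1)(c1ccccc1)c1ccccc1.[I-]; iodine, [I][I]
Why: Stork–Zhao olefination (Wittig reaction of the α-iodo ylide) should give mainly the (Z)-2-iodo-2-alkene with iodine cis to C6, so that the later C3–C4 bond ends cis to C6 as the 4Z alkene requires.

Step 4
Reactants: 7 (3S,4Z)-5-iodo-3-(triethylsilyloxy)hexa-1,4-diene
Product: 8 (3S,4Z)-5-iodohexa-1,4-dien-3-ol
Conditions: HF·pyridine, pyridine, THF, 0 °C
Reagents that add atoms: none
Why: Buffered fluoride desilylation frees the bis-allylic C6 hydroxyl without ionizing it.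

Step 5
Reactants: 9 2-(bromomethyl)acrylic acid; 10 potassium acetate
Product: 11 2-(acetoxymethyl)acrylic acid
Conditions: KOAc (3 equiv), AcOH, 60 °C
Reagents that add atoms: potassium acetate, CC(=O)[O-].[K+]
Why: SN2 displacement of the allylic bromide by acetate in acetic acid, where the substrate carboxylic acid stays protonated and does not compete as a nucleophile.

Step 6
Reactants: 8 (3S,4Z)-5-iodohexa-1,4-dien-3-ol; 11 2-(acetoxymethyl)acrylic acid
Product: 13 (3S,4Z)-5-iodohexa-1,4-dien-3-yl 2-(acetoxymethyl)prop-2-enoate, via acid chloride 12 (not isolated)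
Conditions: 11, Me2C=C(Cl)NMe2, CH2Cl2, 0 °C to rt; then 8, 2,6-lutidine, −20 to 0 °C
Reagents that add atoms: none
Why: Acylation through an acid chloride made under neutral conditions, with a hindered non-nucleophilic base so that no amine displaces the allylic acetate in an SN2' sense.

Step 7
Reactants: 13 (3S,4Z)-5-iodohexa-1,4-dien-3-yl 2-(acetoxymethyl)prop-2-enoate
Product: 14 [(5S)-5-[(Z)-2-iodoprop-1-en-1-yl]-2-oxo-2,5-dihydrofuran-3-yl]methyl acetate
Conditions: second-generation Grubbs catalyst RuCl2(=CHPh)(PCy3)(H2IMes) (10 mol%), 1,4-benzoquinone (cat.), toluene (5 mM), 80 °C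
Reagents that add atoms: none
Why: Ring-closing metathesis of the C6 vinyl group with the 1,1-disubstituted acrylate closes the butenolide (C7=C11) with loss of ethylene; the hindered trisubstituted vinyl iodide should not engage the catalyst, and closing the ring before the arm is attached avoids a competing seven-membered closure onto C1=C10.

Step 8
Reactants: 15 but-3-yn-1-ol; 16 tert-butylchlorodimethylsilane
Product: 17 tert-butyl(but-3-yn-1-yloxy)dimethylsilane
Conditions: TBSCl, imidazole, CH2Cl2, 0 °C to rt
Reagents that add atoms: tert-butylchlorodimethylsilane, CC(C)(C)[Si](C)(C)Cl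
Why: Silyl ether formation protects the future C8 hydroxyl through the organometallic steps.

Step 9
Reactants: 17 tert-butyl(but-3-yn-1-yloxy)dimethylsilane; 18 trimethylaluminium; 19 ethylene oxide
Product: 22 (E)-6-(tert-butyldimethylsilyloxy)-4-methylhex-3-en-1-ol, via alkenyl(dimethyl)alane 20 (not isolated), via lithium alanate 21 (not isolated)
Conditions: AlMe3, Cp2ZrCl2 (cat.), CH2Cl2, 0 °C to rt; evaporate, hexane/THF; n-BuLi, −78 to 0 °C; ethylene oxide, −78 °C to rt; dil. HCl
Reagents that add atoms: trimethylaluminium, C[Al](C)C; ethylene oxide, C1CO1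
Why: Zirconium-catalysed carboalumination adds methyl and aluminium syn across the alkyne with methyl on the internal carbon (C10), and the derived alanate opens ethylene oxide with retention, which fixes the E trisubstituted C1=C10 alkene and brings in C2 and C3.

Step 10
Reactants: 22 (E)-6-(tert-butyldimethylsilyloxy)-4-methylhex-3-en-1-ol
Product: 23 (E)-6-(tert-butyldimethylsilyloxy)-4-methylhex-3-enal
Conditions: Dess–Martin periodinane, pyridine, CH2Cl2, 0 °C; used crude
Reagents that add atoms: none
Why: Buffered Dess–Martin oxidation gives the β,γ-unsaturated aldehyde without base-induced migration of the double bond into conjugation.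

Step 11
Reactants: 14 iodobutenolide; 23 (E)-6-(tert-butyldimethylsilyloxy)-4-methylhex-3-enal
Product: 24 [(5R)-5-[(1Z,5E)-8-(tert-butyldimethylsilyloxy)-3-hydroxy-2,6-dimethylocta-1,5-dien-1-yl]-2-oxo-2,5-dihydrofuran-3-yl]methyl acetate (both C3 epimers)
Conditions: CrCl2 (excess), NiCl2 (cat.), DMSO/THF, rt
Reagents that add atoms: none
Why: Nozaki–Hiyama–Kishi coupling: zerovalent nickel inserts into the vinyl iodide with retention of the Z geometry and the organochromium adds to the aldehyde under neutral conditions that spare the enolizable aldehyde, the butenolide and the allylic acetate; C3 is not controlled here and is corrected in steps 12 and 13.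

Step 12
Reactants: 24 carbinol (both C3 epimers)
Product: 25 [(5R)-5-[(1Z,5E)-8-(tert-butyldimethylsilyloxy)-2,6-dimethyl-3-oxoocta-1,5-dien-1-yl]-2-oxo-2,5-dihydrofuran-3-yl]methyl acetate
Conditions: Dess–Martin periodinane, pyridine, CH2Cl2, 0 °C
Reagents that add atoms: none
Why: Dess–Martin oxidation of the allylic alcohol converges both C3 epimers to one Z enone under buffered, non-basic conditions that should not isomerize the skipped enone.

Step 13
Reactants: 25 Z enone
Product: 26 [(5R)-5-[(1Z,3S,5E)-8-(tert-butyldimethylsilyloxy)-3-hydroxy-2,6-dimethylocta-1,5-dien-1-yl]-2-oxo-2,5-dihydrofuran-3-yl]methyl acetate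
Conditions: (R)-2-methyl-CBS-oxazaborolidine, catecholborane, toluene/CH2Cl2, −78 °C
Reagents that add atoms: none
Why: Corey–Bakshi–Shibata reduction, in which the (R)-oxazaborolidine treats the 1-methylalkenyl group (C4) as the large and the C2 methylene as the small substituent and should deliver hydride to give the 3S carbinol, while catecholborane at low temperature leaves the unsaturated lactone alone.

Step 14
Reactants: 26 (3S)-carbinol; 27 isobutyryl chloride
Product: 28 (1Z,3S,5E)-1-[(2R)-4-(acetoxymethyl)-5-oxo-2,5-dihydrofuran-2-yl]-8-(tert-butyldimethylsilyloxy)-2,6-dimethylocta-1,5-dien-3-yl 2-methylpropanoate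
Conditions: iPrCOCl, pyridine, CH2Cl2, 0 °C to rt
Reagents that add atoms: isobutyryl chloride, CC(C)C(Cl)=O
Why: Acylation of the secondary allylic alcohol with the acid chloride and pyridine only (no DMAP), so that the allylic acetate and the γ-hydrogen of the butenolide are not put at risk.

Step 15
Reactants: 28 silyl ether
Product: 29 (1Z,3S,5E)-1-[(2R)-4-(acetoxymethyl)-5-oxo-2,5-dihydrofuran-2-yl]-8-hydroxy-2,6-dimethylocta-1,5-dien-3-yl 2-methylpropanoate
Conditions: HF·pyridine, pyridine, THF, 0 °C to rt
Reagents that add atoms: none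
Why: Buffered fluoride desilylation frees the primary C8 hydroxyl without touching the two esters or the butenolide.

Step 16
Reactants: 29 primary alcohol
Product: 30 (1Z,3S,5E)-1-[(2R)-4-(acetoxymethyl)-5-oxo-2,5-dihydrofuran-2-yl]-2,6-dimethyl-8-oxoocta-1,5-dien-3-yl 2-methylpropanoate
Conditions: Dess–Martin periodinane, pyridine, CH2Cl2, 0 °C; used at once
Reagents that add atoms: none
Why: Buffered Dess–Martin oxidation gives the β,γ-unsaturated C8 aldehyde without double-bond migration.

Step 17
Reactants: 30 seco-aldehyde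
Product: 32 (3S,6R,7R,8R)-8-hydroxy-3-(isobutyryloxy)germacra-1(10)E,4Z,11(13)-trien-12,6-olide, via samarium enolate 31 (not isolated)
Conditions: SmI2 (2.5 equiv), THF, −78 to −30 °C, slow addition of 30 to a final 2 mM; aq. NH4Cl
Reagents that add atoms: none
Why: Proposed new method: SmI2 reduces the C8 aldehyde to a samarium ketyl that adds as a nucleophilic radical to C7, the electron-poor β carbon of the butenolide, and a second electron turns the C11 radical into the samarium enolate 31, which loses the C13 acetate by β-elimination and leaves the C11=C13 methylene. The closest known reactions are SmI2 ketyl–olefin cyclizations of aldehydes onto acrylates and butenolides that form five- to eight-membered rings, and the β-elimination of β-acetoxy samarium enolates; a ten-membered closure of this kind is not known. The ten-membered carbocycle closes in a 10-exo-trig mode (the C7=C11 π bond lies outside the new ring), helped by the three rigid units in the chain (Z-C4=C5, E-C1=C10, planar butenolide) and by high dilution. C7 should be set by attack on the butenolide face anti to the C5 substituent at C6, giving the trans-fused lactone, and C8 by a trivalent samarium bridge between the ketyl oxygen and the lactone carbonyl oxygen, which holds O8 over the lactone (syn to C11) while C9 points back toward C6 and so gives 8R. The step needs the aldehyde to be reduced before the enoate or the allylic acetate, which is secured by using SmI2 in THF at low temperature without HMPA or a proton donor, so that only the samarium-bound aldehyde accepts an electron.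

Step 18
Reactants: 33 angelic acid
Product: 34 (Z)-2-methylbut-2-en-1-ol
Conditions: LiAlH4, Et2O, 0 °C
Reagents that add atoms: none
Why: Hydride reduction of the carboxylic acid to the allylic alcohol with the Z geometry kept.

Step 19
Reactants: 34 (Z)-2-methylbut-2-en-1-ol; 35 tert-butyl hydroperoxide
Product: 36 [(2S,3R)-2,3-dimethyloxiran-2-yl]methanol
Conditions: Ti(OiPr)4, L-(+)-diethyl tartrate, t-BuOOH, 4 Å sieves, CH2Cl2, −20 °C
Reagents that add atoms: tert-butyl hydroperoxide, CC(C)(C)OO
Why: Sharpless asymmetric epoxidation, in which the L-(+)-tartrate complex delivers oxygen to the face of the Z allylic alcohol that gives the (2S,3R) epoxy alcohol and so sets both side-chain stereocenters.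

Step 20
Reactants: 36 epoxy alcohol; 37 sodium chlorite
Product: 38 (2R,3R)-2,3-dimethyloxirane-2-carboxylic acid
Conditions: TEMPO (cat.), NaOCl (cat.), NaClO2, MeCN/phosphate buffer pH 6.7, 35 °C
Reagents that add atoms: sodium chlorite, [Na+].[O-]Cl=O
Why: TEMPO-catalysed chlorite oxidation takes the primary alcohol to the acid near neutral pH, which the oxirane should tolerate (the C2 label changes from S to R by priority only).

Step 21
Reactants: 32 8-hydroxy heliangolide; 38 (2R,3R)-2,3-dimethyloxirane-2-carboxylic acid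
Product: 40 (3S,6R,7R,8R)-8-[(2R,3R)-2,3-dimethyloxirane-2-carbonyloxy]-3-(isobutyryloxy)germacra-1(10)E,4Z,11(13)-trien-12,6-olide, via mixed anhydride 39 (not isolated)
Conditions: 38, 2,4,6-trichlorobenzoyl chloride, Et3N, THF, 0 °C to rt; then 32, DMAP, toluene, rt
Reagents that add atoms: none
Why: Yamaguchi esterification activates the hindered α-quaternary epoxy acid as a mixed anhydride, which acylates the secondary C8 hydroxyl with retention at C8.

Step 22
Reactants: 40 triene ester; 41 3-chloroperbenzoic acid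
Product: 42 (1R,3S,6R,7R,8R,10R)-1,10-epoxy-8-[(2R,3R)-2,3-dimethyloxirane-2-carbonyloxy]-3-(isobutyryloxy)germacra-4Z,11(13)-dien-12,6-olide (target)
Conditions: mCPBA (1.05 equiv), NaHCO3, CH2Cl2, 0 °C
Reagents that add atoms: 3-chloroperbenzoic acid, OOC(=O)c1cccc(Cl)c1
Why: Prilezhaev epoxidation should pick C1=C10, the only alkene without an allylic oxygen or a conjugated carbonyl, and attack on its outer face in the ring conformer with C14 on the β face should give the trans 1β,10α (1R,10R) oxirane.

**Compound list**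

1 | (S)-but-3-ene-1,2-diol | C=C[C@H](O)CO | starting material
2 | chlorotriethylsilane | CC[Si](Cl)(CC)CC | starting material
3 | (S)-3,4-bis(triethylsilyloxy)but-1-ene | C=C[C@H](O[Si](CC)(CC)CC)CO[Si](CC)(CC)CC | intermediate
4 | (S)-2-(triethylsilyloxy)but-3-enal | C=C[C@H](O[Si](CC)(CC)CC)C=O | intermediate
5 | ethyltriphenylphosphonium iodide | CC[P+](c1ccccc1)(c1ccccc1)c1ccccc1.[I-] | starting material
6 | iodine | [I][I] | starting material
7 | (3S,4Z)-5-iodo-3-(triethylsilyloxy)hexa-1,4-diene | C=C[C@H](O[Si](CC)(CC)CC)/C=C(/C)I | intermediate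
8 | (3S,4Z)-5-iodohexa-1,4-dien-3-ol | C=C[C@H](O)/C=C(/C)I | intermediate
9 | 2-(bromomethyl)acrylic acid | C=C(CBr)C(=O)O | starting material
10 | potassium acetate | CC(=O)[O-].[K+] | starting material
11 | 2-(acetoxymethyl)acrylic acid | CC(=O)OCC(=C)C(=O)O | intermediate
12 | 2-(acetoxymethyl)acryloyl chloride | CC(=O)OCC(=C)C(Cl)=O | intermediate
13 | (3S,4Z)-5-iodohexa-1,4-dien-3-yl 2-(acetoxymethyl)prop-2-enoate | C=C[C@H](OC(=O)C(=C)COC(C)=O)/C=C(/C)I | intermediate
14 | [(5S)-5-[(Z)-2-iodoprop-1-en-1-yl]-2-oxo-2,5-dihydrofuran-3-yl]methyl acetate | CC(=O)OCC1=C[C@H](OC1=O)/C=C(/C)I | intermediate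
15 | but-3-yn-1-ol | C#CCCO | starting material
16 | tert-butylchlorodimethylsilane | CC(C)(C)[Si](C)(C)Cl | starting material
17 | tert-butyl(but-3-yn-1-yloxy)dimethylsilane | C#CCCO[Si](C)(C)C(C)(C)C | intermediate
18 | trimethylaluminium | C[Al](C)C | starting material
19 | ethylene oxide | C1CO1 | starting material
20 | [(E)-4-(tert-butyldimethylsilyloxy)-2-methylbut-1-en-1-yl]dimethylalane | C[Al](C)/C=C(\C)CCO[Si](C)(C)C(C)(C)C | intermediate
21 | lithium butyl[(E)-4-(tert-butyldimethylsilyloxy)-2-methylbut-1-en-1-yl]dimethylalanate | [Li+].CCCC[Al-](C)(C)/C=C(\C)CCO[Si](C)(C)C(C)(C)C | intermediate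
22 | (E)-6-(tert-butyldimethylsilyloxy)-4-methylhex-3-en-1-ol | OCC/C=C(\C)CCO[Si](C)(C)C(C)(C)C | intermediate
23 | (E)-6-(tert-butyldimethylsilyloxy)-4-methylhex-3-enal | O=CC/C=C(\C)CCO[Si](C)(C)C(C)(C)C | intermediate
24 | [(5R)-5-[(1Z,5E)-8-(tert-butyldimethylsilyloxy)-3-hydroxy-2,6-dimethylocta-1,5-dien-1-yl]-2-oxo-2,5-dihydrofuran-3-yl]methyl acetate, both C3 epimers | CC(=O)OCC1=C[C@H](OC1=O)/C=C(/C)C(O)C/C=C(\C)CCO[Si](C)(C)C(C)(C)C | intermediate
25 | [(5R)-5-[(1Z,5E)-8-(tert-butyldimethylsilyloxy)-2,6-dimethyl-3-oxoocta-1,5-dien-1-yl]-2-oxo-2,5-dihydrofuran-3-yl]methyl acetate | CC(=O)OCC1=C[C@H](OC1=O)/C=C(/C)C(=O)C/C=C(\C)CCO[Si](C)(C)C(C)(C)C | intermediate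
26 | [(5R)-5-[(1Z,3S,5E)-8-(tert-butyldimethylsilyloxy)-3-hydroxy-2,6-dimethylocta-1,5-dien-1-yl]-2-oxo-2,5-dihydrofuran-3-yl]methyl acetate | CC(=O)OCC1=C[C@H](OC1=O)/C=C(/C)[C@@H](O)C/C=C(\C)CCO[Si](C)(C)C(C)(C)C | intermediate
27 | isobutyryl chloride | CC(C)C(Cl)=O | starting material
28 | (1Z,3S,5E)-1-[(2R)-4-(acetoxymethyl)-5-oxo-2,5-dihydrofuran-2-yl]-8-(tert-butyldimethylsilyloxy)-2,6-dimethylocta-1,5-dien-3-yl 2-methylpropanoate | CC(=O)OCC1=C[C@H](OC1=O)/C=C(/C)[C@@H](OC(=O)C(C)C)C/C=C(\C)CCO[Si](C)(C)C(C)(C)C | intermediate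
29 | (1Z,3S,5E)-1-[(2R)-4-(acetoxymethyl)-5-oxo-2,5-dihydrofuran-2-yl]-8-hydroxy-2,6-dimethylocta-1,5-dien-3-yl 2-methylpropanoate | CC(=O)OCC1=C[C@H](OC1=O)/C=C(/C)[C@@H](OC(=O)C(C)C)C/C=C(\C)CCO | intermediate
30 | (1Z,3S,5E)-1-[(2R)-4-(acetoxymethyl)-5-oxo-2,5-dihydrofuran-2-yl]-2,6-dimethyl-8-oxoocta-1,5-dien-3-yl 2-methylpropanoate (key-step precursor) | CC(=O)OCC1=C[C@H](OC1=O)/C=C(/C)[C@@H](OC(=O)C(C)C)C/C=C(\C)CC=O | intermediate
31 | cyclized bis(diiodosamarium) species: C8 samarium alkoxide and C11=C12 samarium enolate still carrying the C13 acetate | CC(=O)OCC1=C(O[Sm](I)I)O[C@@H]2/C=C(/C)[C@@H](OC(=O)C(C)C)C/C=C(\C)C[C@@H](O[Sm](I)I)[C@@H]12 | intermediate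
32 | (3S,6R,7R,8R)-8-hydroxy-3-(isobutyryloxy)germacra-1(10)E,4Z,11(13)-trien-12,6-olide (key-step product) | C=C1C(=O)O[C@@H]2/C=C(/C)[C@@H](OC(=O)C(C)C)C/C=C(\C)C[C@@H](O)[C@@H]12 | intermediate
33 | angelic acid, (Z)-2-methylbut-2-enoic acid | C/C=C(/C)C(=O)O | starting material
34 | (Z)-2-methylbut-2-en-1-ol | C/C=C(/C)CO | intermediate
35 | tert-butyl hydroperoxide | CC(C)(C)OO | starting material
36 | [(2S,3R)-2,3-dimethyloxiran-2-yl]methanol | OC[C@]1(C)O[C@@H]1C | intermediate
37 | sodium chlorite | [Na+].[O-]Cl=O | starting material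
38 | (2R,3R)-2,3-dimethyloxirane-2-carboxylic acid | OC(=O)[C@]1(C)O[C@@H]1C | intermediate
39 | (2R,3R)-2,3-dimethyloxirane-2-carboxylic 2,4,6-trichlorobenzoic anhydride | Clc1cc(Cl)c(c(Cl)c1)C(=O)OC(=O)[C@]1(C)O[C@@H]1C | intermediate
40 | (3S,6R,7R,8R)-8-[(2R,3R)-2,3-dimethyloxirane-2-carbonyloxy]-3-(isobutyryloxy)germacra-1(10)E,4Z,11(13)-trien-12,6-olide | C=C1C(=O)O[C@@H]2/C=C(/C)[C@@H](OC(=O)C(C)C)C/C=C(\C)C[C@@H](OC(=O)[C@]3(C)O[C@@H]3C)[C@@H]12 | intermediate
41 | 3-chloroperbenzoic acid | OOC(=O)c1cccc(Cl)c1 | starting material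
42 | (1R,3S,6R,7R,8R,10R)-1,10-epoxy-8-[(2R,3R)-2,3-dimethyloxirane-2-carbonyloxy]-3-(isobutyryloxy)germacra-4Z,11(13)-dien-12,6-olide | C=C1C(=O)O[C@@H]2/C=C(/C)[C@@H](OC(=O)C(C)C)C[C@H]3O[C@]3(C)C[C@@H](OC(=O)[C@]3(C)O[C@@H]3C)[C@@H]12 | target

**Step count and risks**

Total steps: 22. Longest linear sequence: 15 steps (1, 2, 3, 4, 6, 7, 11, 12, 13, 14, 15, 16, 17, 21, 22).

Steps most likely to fail:

Step 17. The ten-membered closure may lose to pinacol dimerization or to simple reduction of the ketyl. The ketyl may also add in the acetate-chelated rather than the lactone-chelated orientation, which would give the C8 epimer, and the C8 samarium alkoxide may translactonize onto C12.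

Step 3. The basic ylide may enolize the α-silyloxy β,γ-unsaturated aldehyde (erosion of configuration at C6, migration of the vinyl double bond), and the Z selectivity of the iodo-olefination may be incomplete. The fallback sets out from aldehyde 4 and returns at 8, fixing the geometry through an alkyne instead of a Wittig reaction. Corey–Fuchs dibromo-olefination (CBr4, PPh3, Zn, CH2Cl2, non-basic) gives (S)-(1,1-dibromopenta-1,4-dien-3-yloxy)triethylsilane F1. n-BuLi (2 equiv, THF, −78 °C) followed by MeI gives (S)-triethyl(hex-1-en-4-yn-3-yloxy)silane F2. HF·pyridine gives (S)-hex-1-en-4-yn-3-ol F3. Hydroxyl-directed trans-hydroalumination with NaAlH2(OCH2CH2OMe)2 in THF, then I2 at −78 °C, places aluminium and then iodine on C4 cis to C6 through a five-membered alkoxyaluminate and gives 8 as the Z isomer only.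

Step 22. The peracid may attack the wrong face of C1=C10, or the acid formed may open the new oxirane by transannular cyclization onto C4=C5. The fallback sets out from 32 and returns at 42 with the order of the last two steps reversed and a directed epoxidation. VO(acac)2 and t-BuOOH in CH2Cl2 at 0 °C use the free homoallylic C8 hydroxyl to deliver oxygen to C1=C10 under neutral conditions, giving (1R,3S,6R,7R,8R,10R)-1,10-epoxy-8-hydroxy-3-(isobutyryloxy)germacra-4Z,11(13)-dien-12,6-olide F4. This is then esterified with acid 38 under the Yamaguchi conditions of step 21 to give 42.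

Further compounds
F1 | step 3 | (S)-(1,1-dibromopenta-1,4-dien-3-yloxy)triethylsilane | C=C[C@H](O[Si](CC)(CC)CC)C=C(Br)Br
F2 | step 3 | (S)-triethyl(hex-1-en-4-yn-3-yloxy)silane | C=C[C@H](O[Si](CC)(CC)CC)C#CC
F3 | step 3 | (S)-hex-1-en-4-yn-3-ol | C=C[C@H](O)C#CC
F4 | step 22 | (1R,3S,6R,7R,8R,10R)-1,10-epoxy-8-hydroxy-3-(isobutyryloxy)germacra-4Z,11(13)-dien-12,6-olide | C=C1C(=O)O[C@@H]2/C=C(/C)[C@@H](OC(=O)C(C)C)C[C@H]3O[C@]3(C)C[C@@H](O)[C@@H]12
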